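The closed, stirred vessel held G with E and J, and what I wanted from it was the curve of G up to 20 min.

- Thursday's: G 11 mM; E 1.2 equiv; J 1.5 equiv; the very flask that is asked about, followed so far
- flask: G 11 mM; E 1.20 equiv; J 1.50 equiv; time 20 min

- Thursday's (time / min: G / %, Z / %): 1.33: 41, 60; 2.50: 24, 76; 4.00: 12, 85; 5.00: 9, 88; 6.00: 8, 94

(each reading ± 2 percentage points)

- part of the G that has reacted at 20 min
- share of the unused E that is free and not bound as Q, at 20 min

The charge held more E than G, so G was the limiting reagent. Each G lost takes one E in G + E -> X + Z, so c(E) in equivalents stood at c(G) plus a surplus of 0.200 equiv, provided E was not bound. The rate at any moment was k·c(G)·c(E). The reading of 9% G at 5.00 min, put into the integrated second-order law, gave k times the charged G as 0.988 min⁻¹, a reading that carries the scatter. The curve therefore began with a slope of 1.19 min⁻¹, in fractions of the charged G. As G fell, c(E)/c(G) climbed exponentially at the margin rate 0.198 min⁻¹, the second-order constant times the surplus of the reagent in excess. The knee, where that ratio reached 2 and c(G) equalled the surplus, came by my reckoning at 2.59 min.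

Past the knee I reckoned the curve as a pseudo-first-order tail at 0.198 min⁻¹, which means a half-life of 3.50 min. At 20 min I reckoned 0.326% of G left, far below the surplus, so c = 99.7%. The readings did not show how much E sat in Q, so I could only guess the free share.

The forecast gave 98.5%, below my reckoning, and 80%, saying “Little rate loss by 6 min suggests most E stays free”.

The flask gave 99.7% and 98.8%.

    J ⇌ L (K = 4.00, k = 0.0690 s⁻¹)
    E + X ⇌ Q, settled at all times (K = 1100 M⁻¹)
    G + E → X + Z (k = 1.60 M⁻¹ s⁻¹)
    X + J ⇌ D (K = 1.00 × 10⁶ M⁻¹, k = 85.0 M⁻¹ s⁻¹)

In the flask at 20.0 min Q stood at 0.0275 mM. Over the second half of the flask's run G fell from 2.87% to 0.320%, a slope of 0.219 min⁻¹ against my margin rate of 0.198 min⁻¹. In the neighbour charged with 0.720 equiv of E, the surplus lay with G at 0.280 equiv, so I reckoned its margin rate as 0.277 min⁻¹. Over 20 min that put free E at 0.110% of its charge, and that neighbour held 0.093%.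

The readings are simulated on assumed constants; the scatter is artificial.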